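Ring A is built from open-chain carbon and aromatized late. Its ether carbon C3 sits between C2 (Br) and C4 (OH) exactly as the central carbon of a cyclohexane-1,3-dione sits between two carbonyls, so C2 and C4 begin as carbonyl carbons and the crowded C3–O–C1' link to ring B is made beforehand by phenol alkylation at an sp3 carbon. In one operation dimethyl malonate adds to an aryloxymethyl vinyl ketone (bond C1–C6) and the aryloxy-bearing ketone carbon closes onto a malonate ester (bond C2–C3), giving ring A as a 2-aryloxy-1,3-dione ester. The precursor is a 1-aryloxybut-3-en-2-one whose ring-B aldehyde is masked as a 1,3-dioxolane.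

Key step: step 4

Remarks on the chemistry:
- The target has no stereocentre. The two stereocentres created in step 4 are racemic and disappear in step 5.
- Atom labels: ring A is C1 (CH2OH), C2 (Br), C3 (O-aryl), C4 (OH), C5 (Br), C6 (H). Ring B is C1' (ether carbon), C2' (CH2OH), C3' (H), C4' (Br), C5' and C6' (OH).
- The side chain is introduced directly as the Weinreb amide, which saves an ester-to-amide step.
- The aldehyde is carried as a cyclic acetal, which should tolerate the weakly acidic quench of step 3 and the acidification of step 4 better than an open-chain acetal. It is released only once ring A is aromatic, so that C3 can no longer add to it.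
- Assumption: in step 5 the dioxolane is taken to exchange at least partly with methanol; both acetal forms (10 and 11) converge on aldehyde 12 in the acidic finish.

Step 1
Reactants: 1 2-hydroxy-3,4-dimethoxybenzaldehyde; 2 2-chloro-N-methoxy-N-methylacetamide
Product: 3 2-(6-formyl-2,3-dimethoxyphenoxy)-N-methoxy-N-methylacetamide
Conditions: K2CO3, NaI (cat.), DMF, 60 °C
Reagents that add atoms: none
Why: Williamson ether synthesis, in which the phenoxide displaces halide at an unhindered primary carbon; this fixes the C1'–O–C3 oxygen without any coupling at a doubly ortho-substituted aryl carbon and delivers the Weinreb amide directly.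

Step 2
Reactants: 3 2-(6-formyl-2,3-dimethoxyphenoxy)-N-methoxy-N-methylacetamide
Product: 4 2-[6-(1,3-dioxolan-2-yl)-2,3-dimethoxyphenoxy]-N-methoxy-N-methylacetamide
Conditions: ethylene glycol, p-TsOH (cat.), toluene, reflux, Dean–Stark
Reagents that add atoms: ethylene glycol, OCCO
Why: Acid-catalysed acetalization driven by azeotropic removal of water; the Weinreb amide is inert, and the acetal shields the aldehyde from the Grignard reagent and from aldol (benzofuran-forming) attack in the basic annulation.

Step 3
Reactants: 4 2-[6-(1,3-dioxolan-2-yl)-2,3-dimethoxyphenoxy]-N-methoxy-N-methylacetamide; 5 vinylmagnesium bromide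
Product: 6 1-[6-(1,3-dioxolan-2-yl)-2,3-dimethoxyphenoxy]but-3-en-2-one
Conditions: THF, −78 to 0 °C; inverse quench into cold aq. citric acid/Et2O; used crude at once (BHT)
Reagents that add atoms: none
Why: Weinreb ketone synthesis, in which the chelated tetrahedral magnesium adduct prevents over-addition and collapses only on quench; the cold weakly acidic quench should protonate the liberated N,O-dimethylhydroxylamine before it can add to the enone, while the brief contact should leave the dioxolane in place.

Step 4
Reactants: 6 1-[6-(1,3-dioxolan-2-yl)-2,3-dimethoxyphenoxy]but-3-en-2-one; 7 dimethyl malonate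
Product: 9 methyl 3-[6-(1,3-dioxolan-2-yl)-2,3-dimethoxyphenoxy]-2,4-dioxocyclohexane-1-carboxylate (racemic enol mixture), via Michael adduct 8 (not isolated)
Conditions: NaOMe, MeOH, 0 °C then reflux; AcOH to pH 5 at 0 °C
Reagents that add atoms: none
Why: Sodium dimethyl malonate adds in a conjugate sense to the vinyl ketone (bond C1–C6) to give 8, proton transfer moves the charge to the α-carbon that bears the aryloxy group, and this enolate attacks one malonate ester and expels methoxide (bond C2–C3). The closest known reaction type is the Michael–Claisen (Dieckmann-type) annulation of enones with malonates to dihydroresorcylate esters. Ring A closes by a 6-exo-trig acyl substitution. The stereocentres formed at C1 and C3 are not controlled and need not be, because 9 is a racemic, enolized tricarbonyl and both carbons become sp2 in step 5. The selectivity required is regiochemical and is secured by ring size and by the protecting group: only the OCH2 carbon reaches a malonate ester through a six-membered transition state (the other α-carbon would give a four-membered ring), and the dioxolane removes the ring-B aldehyde as a competing electrophile. Irreversible deprotonation of the acidic product pulls the equilibria forward, and slow addition of 6 to excess malonate anion suppresses enone oligomerization and double addition.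

Step 5
Reactants: 9 methyl 3-[6-(1,3-dioxolan-2-yl)-2,3-dimethoxyphenoxy]-2,4-dioxocyclohexane-1-carboxylate
Product: 12 methyl 3-(6-formyl-2,3-dimethoxyphenoxy)-2-hydroxy-4-methoxybenzoate, via dioxolane salicylate 10 (not isolated), via dimethyl acetal salicylate 11 (not isolated)
Conditions: I2 (2.2 equiv), MeOH, reflux; then 1 M HCl, THF, rt
Reagents that add atoms: methanol, CO; water, O
Why: Iodine–methanol oxidative aromatization of a cyclic 1,3-dione, in which methanolic HI should turn the C4 carbonyl (remote from the ester and less hindered) into its methyl enol ether, iodination–dehydroiodination removes two hydrogens, and the ester-flanked C2 oxygen emerges as the chelated phenol; the acetal is then hydrolysed in the acidic finish.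

Step 6
Reactants: 12 methyl 3-(6-formyl-2,3-dimethoxyphenoxy)-2-hydroxy-4-methoxybenzoate
Product: 13 methyl 3-(6-formyl-2,3-dimethoxyphenoxy)-4-methoxy-2-(trifluoromethanesulfonyloxy)benzoate
Conditions: Tf2O, pyridine, CH2Cl2, 0 °C to rt
Reagents that add atoms: trifluoromethanesulfonic anhydride, O=S(=O)(OS(=O)(=O)C(F)(F)F)C(F)(F)F
Why: O-Sulfonylation of the only free hydroxyl; salicylate phenols, although chelated, are triflated readily under these conditions and the aldehyde and ester are untouched.

Step 7
Reactants: 13 methyl 3-(6-formyl-2,3-dimethoxyphenoxy)-4-methoxy-2-(trifluoromethanesulfonyloxy)benzoate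
Product: 14 methyl 2-bromo-3-(6-formyl-2,3-dimethoxyphenoxy)-4-methoxybenzoate
Conditions: Pd2(dba)3 (cat.), t-BuBrettPhos, KBr, KF, 1,4-dioxane, 130 °C
Reagents that add atoms: potassium bromide, [K+].[Br-]
Why: Palladium-catalysed conversion of an aryl triflate into an aryl bromide, in which zerovalent palladium inserts into the ester-activated C2–OTf bond, bromide replaces triflate on divalent palladium, and the bulky biarylphosphine forces C–Br reductive elimination; ring B has no C–H ortho to the ether oxygen, so cyclization to a dibenzofuran cannot compete.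

Step 8
Reactants: 14 methyl 2-bromo-3-(6-formyl-2,3-dimethoxyphenoxy)-4-methoxybenzoate
Product: 15 methyl 2,5-dibromo-3-(4-bromo-6-formyl-2,3-dimethoxyphenoxy)-4-methoxybenzoate
Conditions: Br2 (2.5 equiv), AcOH, rt to 70 °C
Reagents that add atoms: bromine, BrBr
Why: Electrophilic aromatic bromination, directed in each ring by the one methoxy group that can lie in the ring plane and has a single free ortho position (C5 in ring A, also para to C2–Br; C4' in ring B, also para to the ether oxygen and meta to the aldehyde), whereas C6 and C3' are ortho to a carbonyl group and para only to twisted, weakly donating oxygens.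

Step 9
Reactants: 15 methyl 2,5-dibromo-3-(4-bromo-6-formyl-2,3-dimethoxyphenoxy)-4-methoxybenzoate
Product: 16 methyl 2,5-dibromo-3-(4-bromo-6-formyl-2,3-dihydroxyphenoxy)-4-hydroxybenzoate
Conditions: BBr3 (7 equiv), CH2Cl2, −78 to 0 °C; ice-water
Reagents that add atoms: none
Why: Lewis-acid cleavage of the three aryl methyl ethers (O-complexation, then bromide attack on methyl); the diaryl ether, aryl bromides, aldehyde and, at low temperature, the methyl ester should survive, and keeping both benzylic carbons at the carbonyl level prevents their conversion into benzylic bromides.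

Step 10
Reactants: 16 methyl 2,5-dibromo-3-(4-bromo-6-formyl-2,3-dihydroxyphenoxy)-4-hydroxybenzoate
Product: 17 3-bromo-6-[2,5-dibromo-6-hydroxy-3-(hydroxymethyl)phenoxy]-5-(hydroxymethyl)benzene-1,2-diol (CNP0104332.0)
Conditions: i-Bu2AlH (10 equiv), THF, −78 to 0 °C; aq. potassium sodium tartrate
Reagents that add atoms: none
Why: Hydride reduction of ester and aldehyde to the two primary alcohols; the phenols are first converted into aluminium phenoxides, which should not block reduction, aryl bromides are inert to i-Bu2AlH at this temperature, and the near-neutral tartrate work-up avoids quinone-methide chemistry of the 4-hydroxybenzyl alcohols.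

Compound list
1 | 2-hydroxy-3,4-dimethoxybenzaldehyde | O=Cc1ccc(OC)c(OC)c1O | starting material
2 | 2-chloro-N-methoxy-N-methylacetamide | CON(C)C(=O)CCl | starting material
3 | 2-(6-formyl-2,3-dimethoxyphenoxy)-N-methoxy-N-methylacetamide | CON(C)C(=O)COc1c(C=O)ccc(OC)c1OC | intermediate
4 | 2-[6-(1,3-dioxolan-2-yl)-2,3-dimethoxyphenoxy]-N-methoxy-N-methylacetamide | CON(C)C(=O)COc1c(C2OCCO2)ccc(OC)c1OC | intermediate
5 | vinylmagnesium bromide | C=C[Mg]Br | starting material
6 | 1-[6-(1,3-dioxolan-2-yl)-2,3-dimethoxyphenoxy]but-3-en-2-one | C=CC(=O)COc1c(C2OCCO2)ccc(OC)c1OC | intermediate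
7 | dimethyl malonate | COC(=O)CC(=O)OC | starting material
8 | dimethyl 2-{4-[6-(1,3-dioxolan-2-yl)-2,3-dimethoxyphenoxy]-3-oxobutyl}propanedioate (Michael adduct; not isolated) | COC(=O)C(CCC(=O)COc1c(C2OCCO2)ccc(OC)c1OC)C(=O)OC | intermediate
9 | methyl 3-[6-(1,3-dioxolan-2-yl)-2,3-dimethoxyphenoxy]-2,4-dioxocyclohexane-1-carboxylate (racemic; enolized) | COC(=O)C1CCC(=O)C(Oc2c(C3OCCO3)ccc(OC)c2OC)C1=O | intermediate
10 | methyl 3-[6-(1,3-dioxolan-2-yl)-2,3-dimethoxyphenoxy]-2-hydroxy-4-methoxybenzoate (not isolated) | COC(=O)c1ccc(OC)c(Oc2c(C3OCCO3)ccc(OC)c2OC)c1O | intermediate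
11 | methyl 3-[6-(dimethoxymethyl)-2,3-dimethoxyphenoxy]-2-hydroxy-4-methoxybenzoate (not isolated) | COC(=O)c1ccc(OC)c(Oc2c(C(OC)OC)ccc(OC)c2OC)c1O | intermediate
12 | methyl 3-(6-formyl-2,3-dimethoxyphenoxy)-2-hydroxy-4-methoxybenzoate | COC(=O)c1ccc(OC)c(Oc2c(C=O)ccc(OC)c2OC)c1O | intermediate
13 | methyl 3-(6-formyl-2,3-dimethoxyphenoxy)-4-methoxy-2-(trifluoromethanesulfonyloxy)benzoate | COC(=O)c1ccc(OC)c(Oc2c(C=O)ccc(OC)c2OC)c1OS(=O)(=O)C(F)(F)F | intermediate
14 | methyl 2-bromo-3-(6-formyl-2,3-dimethoxyphenoxy)-4-methoxybenzoate | COC(=O)c1ccc(OC)c(Oc2c(C=O)ccc(OC)c2OC)c1Br | intermediate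
15 | methyl 2,5-dibromo-3-(4-bromo-6-formyl-2,3-dimethoxyphenoxy)-4-methoxybenzoate | COC(=O)c1cc(Br)c(OC)c(Oc2c(C=O)cc(Br)c(OC)c2OC)c1Br | intermediate
16 | methyl 2,5-dibromo-3-(4-bromo-6-formyl-2,3-dihydroxyphenoxy)-4-hydroxybenzoate | COC(=O)c1cc(Br)c(O)c(Oc2c(C=O)cc(Br)c(O)c2O)c1Br | intermediate
17 | 3-bromo-6-[2,5-dibromo-6-hydroxy-3-(hydroxymethyl)phenoxy]-5-(hydroxymethyl)benzene-1,2-diol (achiral) | OCc1cc(Br)c(O)c(Oc2c(CO)cc(Br)c(O)c2O)c1Br | target

Total step count: 10. Longest linear sequence: 10 steps (1 to 17).

Steps most likely to fail

1. Step 7. The bromide-for-triflate exchange takes place at a carbon flanked by an ester and an aryloxy group and may be slow, so that S–O cleavage of the triflate back to the phenol, or reduction of the arylpalladium intermediate, outruns C–Br reductive elimination. Fallback, setting out from 13: Miyaura borylation (PdCl2(dppf), B2pin2, KOAc, 1,4-dioxane, 90 °C) should give methyl 3-(6-formyl-2,3-dimethoxyphenoxy)-4-methoxy-2-(4,4,5,5-tetramethyl-1,3,2-dioxaborolan-2-yl)benzoate F1. Bromodeboronation with CuBr2 in MeOH/H2O at 80 °C should then give 14, where the route is rejoined.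

2. Step 5. The oxidation may stall at the enol ether stage, methylation may spread to O2, or the aldehyde may be unmasked before ring A is aromatic, so that C3 adds to it. Fallback, setting out from 9: dehydrogenation over Pd/C in boiling mesitylene (neutral, acetal retained) should give methyl 3-[6-(1,3-dioxolan-2-yl)-2,3-dimethoxyphenoxy]-2,4-dihydroxybenzoate F2. Methylation of the non-chelated, more acidic O4 (MeI, K2CO3, acetone, rt) then gives 10, and 1 M HCl in THF hydrolyses 10 to 12, where the route is rejoined.

3. Step 8. Ring A is deactivated by ester and bromine and may brominate slowly or partly at C6, while forcing conditions may begin to oxidize the aldehyde. Fallback, setting out from 14: demethylation first (BBr3, CH2Cl2, −78 to 0 °C) should give methyl 2-bromo-3-(6-formyl-2,3-dihydroxyphenoxy)-4-hydroxybenzoate F3. Phenol-directed bromination under mild conditions (Br2, 2 equiv, NaOAc, AcOH, rt) should then send bromine to C5, the only free position ortho to the C4 hydroxyl, and to C4', ortho to the C5' hydroxyl. This gives 16, where the route is rejoined.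

Further compounds
F1 | step 7 | methyl 3-(6-formyl-2,3-dimethoxyphenoxy)-4-methoxy-2-(4,4,5,5-tetramethyl-1,3,2-dioxaborolan-2-yl)benzoate | COC(=O)c1ccc(OC)c(Oc2c(C=O)ccc(OC)c2OC)c1B1OC(C)(C)C(C)(C)O1
F2 | step 5 | methyl 3-[6-(1,3-dioxolan-2-yl)-2,3-dimethoxyphenoxy]-2,4-dihydroxybenzoate | COC(=O)c1ccc(O)c(Oc2c(C3OCCO3)ccc(OC)c2OC)c1O
F3 | step 8 | methyl 2-bromo-3-(6-formyl-2,3-dihydroxyphenoxy)-4-hydroxybenzoate | COC(=O)c1ccc(O)c(Oc2c(C=O)ccc(O)c2O)c1Br
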